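Readings and results are calculated with made-up constants, and the scatter is random.

Time had stopped paying in the teal run, the flask in question at 60 °C: it read 26.8% at 20.0 h and 27.0% at 25.0 h, a step of 0.2 percentage points against a scatter of 0.3 points. I had to decide what to do with this flask at 30 h.

| flask | starting complex | incoming ligand | temperature | remark | time |
|---|---|---|---|---|---|
| teal | 0.10 M | 0.060 M | 60 °C | the very flask that is asked about, followed so far |  |
| green | 0.050 M | 0.060 M | 66 °C | run made earlier |  |
| flask | 0.10 M | 0.0600 M | 60 °C |  | 30 h |

- teal (time / h: complex with one exchanged / %): 6.00: 23.4; 12.0: 26.0; 20.0: 26.8; 25.0: 27.0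
- green (time / h: complex with one exchanged / %): 0.833: 23.9; 2.00: 24.1; 4.00: 26.1; 6.00: 27.8

(scatter of a reading: 0.3 percentage points)

- epsilon: at 30 h take out 90% of the leaving ligand then present, then wait 2.5 d
- eta: at 30 h raise the temperature by 25 K, then wait 2.5 d
- alpha: change nothing and wait 2.5 d more
- zeta: at 30 h add incoming ligand, 100% of the amount charged, then wait 2.5 d

* complex with one exchanged, in percent of the starting complex first charged, at 30 h
* the remedy with the largest gain of complex with one exchanged, or "none" below 2 percentage points (epsilon / eta / alpha / zeta / none)
* complex with one exchanged present, in percent of the starting complex first charged, after alpha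
* complex with one exchanged present, in percent of the starting complex first charged, after zeta

- the volume of additions can be left aside
- the numbers in the tables scatter by 0.3 percentage points (one standard deviation)

The green run stood at 23.9% by 0.833 h, then took until 6.00 h to add 3.9 points, so I read a fast uptake of incoming ligand followed by a slow sharing-out among the complexes. I assumed a second exchange and took incoming ligand as the limiting reagent, with its free remainder left out of the count. The flask then has a budget of 0.600 exchanges per starting complex charged. The last teal reading puts complex with one exchanged at 27.0%, which on this count leaves 16.5% as complex with two exchanged and 56.5% as starting complex. These fractions give 1.28 for the sharing quotient, complex with two exchanged times starting complex over the square of complex with one exchanged, an estimate that carries the scatter of the teal reading.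

Leaving ligand does not appear in the quotient, and I took waiting to change neither quotient nor budget, so I expected about 27.0% at 30 h and less than 2 points from epsilon or alpha. Zeta raises the budget to 1.20; at the same quotient that gives 29.8%, a gain of 2.8 points. Heat might move the quotient, but I could not read by how much: the green run differs from the teal run in temperature and in charge, and it was still rising at its last reading. I committed to zeta.

The forecast gave 27.2% at 30 h, 27.2% after alpha and 39% after zeta against my 29.8%, and chose zeta, reading “a reversible exchange at equilibrium”. The flask gave 27.7%, 28.3% after alpha and 32.1% after zeta, but the largest gain was 7.9 points from eta, with 4.4 points from zeta.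

    starting complex + incoming ligand ⇌ leaving ligand + complex with one exchanged (K = 21.0, k = 0.150 L mol⁻¹ min⁻¹, Ea = 83.0 kJ mol⁻¹, ΔH = −10.0 kJ mol⁻¹)
    complex with one exchanged + incoming ligand ⇌ leaving ligand + complex with two exchanged (K = 22.0, k = 0.370 L mol⁻¹ min⁻¹, Ea = 58.0 kJ mol⁻¹, ΔH = −45.0 kJ mol⁻¹)
    complex with two exchanged + incoming ligand ⇌ leaving ligand + complex with three exchanged (K = 0.640, k = 0.0510 L mol⁻¹ min⁻¹, Ea = 72.0 kJ mol⁻¹, ΔH = 27.0 kJ mol⁻¹)
    (constants at 60 °C)

In the flask, half the turnover of the first exchange was done by 0.595 h and of the second by 0.792 h, far earlier than 30 h, and at 30 h the first ran backward at 96.2% of its forward rate, with 2.35% of the incoming ligand charge left. Counted on the same budget, the 35.6% of this flask after eta corresponds to a quotient of 0.503, lower than my 1.28, and for the neighbour charged with 0.25 M of starting complex, a budget of 0.240 at 1.28 gave me 15.9%, where that flask held 16.3% at 30.0 h.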